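The dihydropyridine ring is cut at N2, both C–N bonds at once: C1 becomes an aryl methyl ketone and C3 a secondary alcohol of inverted configuration. The key step exploits this 1,5-relationship of C1 and C3 through C8a, C4a and C4: in one flask the hydroxyl is replaced by azide with inversion and the azide is condensed onto the ketone (Mitsunobu, Staudinger, aza-Wittig), which inserts N2, fixes (S)-C3 and closes the ring. The precursor arises from a biaryl benzoic acid by carboxylate-directed C–H alkylation with (R)-propylene oxide at C4a, the only C–H ortho to the carboxyl because C8 bears OMe; the resulting temporary lactone is opened with MeLi.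

Key step: step 12

Remark: the target SMILES defines no configuration for the hindered biaryl axis, so only C3 is controlled and all biaryl compounds of the route are taken as mixtures (or equilibrating pairs) of rotamers about that axis; locants C1 to C8a are those of the isoquinoline ring of the target, and tosyl means 4-methylbenzenesulfonyl.

Step 1
Reactants: 1 N,N-diethyl-2-methoxybenzamide; 2 3-bromo-2-methylprop-1-ene
Product: 3 N,N-diethyl-2-methoxy-6-(2-methylprop-2-en-1-yl)benzamide
Conditions: s-BuLi, TMEDA, THF, −78 °C; MgBr2·OEt2; then 2, −78 °C to rt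
Reagents that add atoms: none
Why: Directed ortho-metalation places lithium at the only position ortho to the strongly directing diethylamide, and the arylmagnesium bromide formed by transmetalation is allylated by the symmetric 2-methylallyl bromide, which gives one product whether attack is direct or allylic.

Step 2
Reactants: 3 N,N-diethyl-2-methoxy-6-(2-methylprop-2-en-1-yl)benzamide
Product: 4 8-methoxy-3-methylnaphthalen-1-ol
Conditions: LiN(i-Pr)2 (2.2 equiv), THF, −78 °C to rt; aq. HCl
Reagents that add atoms: none
Why: Anionic ring annulation of an ortho-allylbenzamide: the benzylic-allylic anion attacks the amide carbonyl through its terminal carbon, diethylamide is expelled and the dienone tautomerises to the naphthol, with OMe peri to OH and the methyl group meta to it.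

Step 3
Reactants: 4 8-methoxy-3-methylnaphthalen-1-ol
Product: 5 8-methoxy-3-methylnaphthalen-1-yl 4-methylbenzenesulfonate
Conditions: TsCl, Et3N, DMAP (cat.), CH2Cl2, 0 °C to rt
Reagents that add atoms: p-toluenesulfonyl chloride, Cc1ccc(cc1)S(Cl)(=O)=O
Why: O-Sulfonylation of the naphthol gives an aryl sulfonate that should last until the final hydrolysis and that deactivates the methyl-bearing ring for the bromination that follows.

Step 4
Reactants: 5 8-methoxy-3-methylnaphthalen-1-yl 4-methylbenzenesulfonate
Product: 6 5-bromo-8-methoxy-3-methylnaphthalen-1-yl 4-methylbenzenesulfonate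
Conditions: NBS, MeCN, 0 °C to rt, dark
Reagents that add atoms: N-bromosuccinimide, BrN1C(=O)CCC1=O
Why: Electrophilic aromatic bromination should go para to the methoxy group (C5), since the other ring carries the electron-poor sulfonate and 1-alkoxynaphthalenes prefer para over ortho attack.

Step 5
Reactants: 7 methyl 2,4-dihydroxybenzoate
Product: 8 methyl 2,4-dihydroxy-3-iodobenzoate
Conditions: iodine (0.4 equiv), HIO3 (0.2 equiv), EtOH/H2O, 40 °C
Reagents that add atoms: iodine, [I][I]; iodic acid, O[I](=O)=O
Why: Oxidative electrophilic iodination of a 4-acylresorcinol is directed to C3, the position ortho to both hydroxyl groups, as in the iodination of resorcinol between its hydroxyls.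

Step 6
Reactants: 8 methyl 2,4-dihydroxy-3-iodobenzoate
Product: 9 methyl 2-hydroxy-3-iodo-4-(tosyloxy)benzoate
Conditions: TsCl (1.05 equiv), K2CO3, acetone, rt
Reagents that add atoms: p-toluenesulfonyl chloride, Cc1ccc(cc1)S(Cl)(=O)=O
Why: The 4-hydroxyl is the more acidic phenol while the 2-hydroxyl is held in a hydrogen bond to the ester carbonyl, so one equivalent of sulfonyl chloride should sulfonylate O4 selectively.

Step 7
Reactants: 9 methyl 2-hydroxy-3-iodo-4-(tosyloxy)benzoate
Product: 10 methyl 3-iodo-2-methoxy-4-(tosyloxy)benzoate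
Conditions: MeI, Cs2CO3, DMF, 40 °C
Reagents that add atoms: iodomethane, [CH3][I]
Why: Williamson methylation of the remaining chelated phenol under non-nucleophilic basic conditions leaves the sulfonate and the aryl iodide untouched.

Step 8
Reactants: 6 5-bromo-8-methoxy-3-methylnaphthalen-1-yl 4-methylbenzenesulfonate; 10 methyl 3-iodo-2-methoxy-4-(tosyloxy)benzoate
Product: 12 methyl 2-methoxy-3-[4-methoxy-7-methyl-5-(tosyloxy)naphthalen-1-yl]-4-(tosyloxy)benzoate, via naphthylboronic pinacol ester 11 (not isolated)
Conditions: 6, B2pin2, PdCl2(dppf), KOAc, 1,4-dioxane, 90 °C; then 10, Pd(OAc)2, SPhos, aq. K3PO4, 80 °C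
Reagents that add atoms: none
Why: Miyaura borylation of the bromide followed in the same flask by Suzuki–Miyaura coupling forms the biaryl bond, the aryl iodide undergoing oxidative addition far faster than either aryl sulfonate and the biaryl phosphine supporting the hindered coupling.

Step 9
Reactants: 12 methyl 2-methoxy-3-[4-methoxy-7-methyl-5-(tosyloxy)naphthalen-1-yl]-4-(tosyloxy)benzoate
Product: 13 2-methoxy-3-[4-methoxy-7-methyl-5-(tosyloxy)naphthalen-1-yl]-4-(tosyloxy)benzoic acid
Conditions: LiOH, THF/H2O, rt; then aq. HCl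
Reagents that add atoms: lithium hydroxide, [Li+].[OH-]
Why: Saponification of the methyl ester at room temperature should be faster than attack of hydroxide on the two aryl sulfonates and frees the carboxylate that directs the next step.

Step 10
Reactants: 13 2-methoxy-3-[4-methoxy-7-methyl-5-(tosyloxy)naphthalen-1-yl]-4-(tosyloxy)benzoic acid; 14 (R)-2-methyloxirane
Product: 15 (3R)-8-methoxy-3-methyl-7-[4-methoxy-7-methyl-5-(tosyloxy)naphthalen-1-yl]-1-oxo-3,4-dihydro-1H-isochromen-6-yl 4-methylbenzenesulfonate
Conditions: 14 (3 equiv), Pd(OAc)2 (10 mol %), Ac-Val-OH (20 mol %), KOAc, (CF3)2CHOH, 75 °C, sealed tube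
Reagents that add atoms: none
Why: Carboxylate-directed ortho C–H palladation by divalent palladium can occur only at C4a–H (the other ortho position carries OMe), the aryl–palladium bond opens the strained epoxide at its CH2 terminus in an SN2 sense and the alkoxide lactonises, so the stereocenter of 14 is carried over unchanged as (R)-C3.

Step 11
Reactants: 15 (3R)-8-methoxy-3-methyl-7-[4-methoxy-7-methyl-5-(tosyloxy)naphthalen-1-yl]-1-oxo-3,4-dihydro-1H-isochromen-6-yl 4-methylbenzenesulfonate
Product: 16 1-{2-[(2R)-2-hydroxypropyl]-6-methoxy-5-[4-methoxy-7-methyl-5-(tosyloxy)naphthalen-1-yl]-4-(tosyloxy)phenyl}ethan-1-one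
Conditions: MeLi (1.05 equiv), THF, −78 °C; AcOH quench at −78 °C
Reagents that add atoms: methyllithium, [Li]C
Why: Mono-addition of an organolithium to a lactone: the tetrahedral lithium alkoxide persists at −78 °C until the acidic quench, so the methyl ketone and the (R)-alcohol are released without second addition, the aryl sulfonates being much less electrophilic at this temperature.

Step 12
Reactants: 16 1-{2-[(2R)-2-hydroxypropyl]-6-methoxy-5-[4-methoxy-7-methyl-5-(tosyloxy)naphthalen-1-yl]-4-(tosyloxy)phenyl}ethan-1-one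
Product: 19 (3S)-8-methoxy-1,3-dimethyl-7-[4-methoxy-7-methyl-5-(tosyloxy)naphthalen-1-yl]-3,4-dihydroisoquinolin-6-yl 4-methylbenzenesulfonate, via (S)-azido ketone 17 (not isolated), via iminophosphorane 18 (not isolated)
Conditions: PPh3, DIAD, (PhO)2P(O)N3 (1.5 equiv each), THF, 0 °C to rt; then PPh3 (1.5 equiv), toluene, 80 °C
Reagents that add atoms: diphenylphosphoryl azide, [N-]=[N+]=NP(=O)(Oc1ccccc1)Oc1ccccc1
Why: Mitsunobu activation turns the secondary hydroxyl of 16 into an alkoxyphosphonium ion that azide displaces in an SN2 reaction with inversion at C3 to give 17, the second portion of PPh3 converts the azide with loss of N2 into iminophosphorane 18 (Staudinger reaction), and the nitrogen of 18 adds to the C1 ketone and expels Ph3PO through a four-membered oxazaphosphetidine (intramolecular aza-Wittig reaction). The closest known reaction type is the Staudinger/aza-Wittig synthesis of cyclic imines from azido ketones, here run in the same flask as the Mitsunobu azidation of the alcohol. The dihydropyridine ring is closed by 6-exo-trig attack of N2 on the C1 carbonyl, which forms the N2=C1 bond last, the C3–N2 bond having been made in the first stage. No stereocenter is created from a prochiral centre: C3 is inverted, so its (S) configuration is controlled by the (R)-carbinol that stems from epoxide 14. The step needs substitution to win over elimination to the propenylarene and needs the ketone to stay passive until the ylide is formed; azide is a small and weakly basic nucleophile, and the ketone, flanked by the C8 methoxy group and the side chain, is inert to the betaine yet held next to the iminophosphorane for ring closure. Regiochemistry of the closure is fixed by the substrate, because C1 has been attached to C8a since the carboxyl stage.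

Step 13
Reactants: 19 (3S)-8-methoxy-1,3-dimethyl-7-[4-methoxy-7-methyl-5-(tosyloxy)naphthalen-1-yl]-3,4-dihydroisoquinolin-6-yl 4-methylbenzenesulfonate
Product: 20 (3S)-7-(5-hydroxy-4-methoxy-7-methylnaphthalen-1-yl)-8-methoxy-1,3-dimethyl-3,4-dihydroisoquinolin-6-ol
Conditions: KOH, 1,4-dioxane/H2O, 80 °C, argon; then aq. HCl to pH 8
Reagents that add atoms: none
Why: Sulfonate ester hydrolysis with S–O cleavage: hydroxide attacks sulfur of both aryl sulfonates and releases the two phenols, while the cyclic imine, the methyl ethers and the non-acidic C3 stereocenter should be unaffected.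

Compound list
1 | N,N-diethyl-2-methoxybenzamide | CCN(CC)C(=O)c1ccccc1OC | starting material
2 | 3-bromo-2-methylprop-1-ene | CC(=C)CBr | starting material
3 | N,N-diethyl-2-methoxy-6-(2-methylprop-2-en-1-yl)benzamide | CCN(CC)C(=O)c1c(CC(C)=C)cccc1OC | intermediate
4 | 8-methoxy-3-methylnaphthalen-1-ol | COc1cccc2cc(C)cc(O)c12 | intermediate
5 | 8-methoxy-3-methylnaphthalen-1-yl 4-methylbenzenesulfonate | COc1cccc2cc(C)cc(OS(=O)(=O)c3ccc(C)cc3)c12 | intermediate
6 | 5-bromo-8-methoxy-3-methylnaphthalen-1-yl 4-methylbenzenesulfonate | COc1ccc(Br)c2cc(C)cc(OS(=O)(=O)c3ccc(C)cc3)c12 | intermediate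
7 | methyl 2,4-dihydroxybenzoate | COC(=O)c1ccc(O)cc1O | starting material
8 | methyl 2,4-dihydroxy-3-iodobenzoate | COC(=O)c1ccc(O)c(I)c1O | intermediate
9 | methyl 2-hydroxy-3-iodo-4-(tosyloxy)benzoate | COC(=O)c1ccc(OS(=O)(=O)c2ccc(C)cc2)c(I)c1O | intermediate
10 | methyl 3-iodo-2-methoxy-4-(tosyloxy)benzoate | COC(=O)c1ccc(OS(=O)(=O)c2ccc(C)cc2)c(I)c1OC | intermediate
11 | 8-methoxy-3-methyl-5-(4,4,5,5-tetramethyl-1,3,2-dioxaborolan-2-yl)naphthalen-1-yl 4-methylbenzenesulfonate | COc1ccc(B2OC(C)(C)C(C)(C)O2)c2cc(C)cc(OS(=O)(=O)c3ccc(C)cc3)c12 | intermediate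
12 | methyl 2-methoxy-3-[4-methoxy-7-methyl-5-(tosyloxy)naphthalen-1-yl]-4-(tosyloxy)benzoate | COC(=O)c1ccc(OS(=O)(=O)c2ccc(C)cc2)c(c1OC)-c1ccc(OC)c2c(OS(=O)(=O)c3ccc(C)cc3)cc(C)cc12 | intermediate
13 | 2-methoxy-3-[4-methoxy-7-methyl-5-(tosyloxy)naphthalen-1-yl]-4-(tosyloxy)benzoic acid | OC(=O)c1ccc(OS(=O)(=O)c2ccc(C)cc2)c(c1OC)-c1ccc(OC)c2c(OS(=O)(=O)c3ccc(C)cc3)cc(C)cc12 | intermediate
14 | (R)-2-methyloxirane | C[C@@H]1CO1 | starting material
15 | (3R)-8-methoxy-3-methyl-7-[4-methoxy-7-methyl-5-(tosyloxy)naphthalen-1-yl]-1-oxo-3,4-dihydro-1H-isochromen-6-yl 4-methylbenzenesulfonate | C[C@@H]1Cc2cc(OS(=O)(=O)c3ccc(C)cc3)c(c(OC)c2C(=O)O1)-c1ccc(OC)c2c(OS(=O)(=O)c3ccc(C)cc3)cc(C)cc12 | intermediate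
16 | 1-{2-[(2R)-2-hydroxypropyl]-6-methoxy-5-[4-methoxy-7-methyl-5-(tosyloxy)naphthalen-1-yl]-4-(tosyloxy)phenyl}ethan-1-one | CC(=O)c1c(C[C@@H](C)O)cc(OS(=O)(=O)c2ccc(C)cc2)c(c1OC)-c1ccc(OC)c2c(OS(=O)(=O)c3ccc(C)cc3)cc(C)cc12 | intermediate
17 | 1-{2-[(2S)-2-azidopropyl]-6-methoxy-5-[4-methoxy-7-methyl-5-(tosyloxy)naphthalen-1-yl]-4-(tosyloxy)phenyl}ethan-1-one | CC(=O)c1c(C[C@H](C)N=[N+]=[N-])cc(OS(=O)(=O)c2ccc(C)cc2)c(c1OC)-c1ccc(OC)c2c(OS(=O)(=O)c3ccc(C)cc3)cc(C)cc12 | intermediate
18 | 1-{2-[(2S)-2-(triphenylphosphoranylideneamino)propyl]-6-methoxy-5-[4-methoxy-7-methyl-5-(tosyloxy)naphthalen-1-yl]-4-(tosyloxy)phenyl}ethan-1-one | CC(=O)c1c(C[C@H](C)N=P(c2ccccc2)(c2ccccc2)c2ccccc2)cc(OS(=O)(=O)c2ccc(C)cc2)c(c1OC)-c1ccc(OC)c2c(OS(=O)(=O)c3ccc(C)cc3)cc(C)cc12 | intermediate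
19 | (3S)-8-methoxy-1,3-dimethyl-7-[4-methoxy-7-methyl-5-(tosyloxy)naphthalen-1-yl]-3,4-dihydroisoquinolin-6-yl 4-methylbenzenesulfonate | COc1c2c(cc(OS(=O)(=O)c3ccc(C)cc3)c1-c1ccc(OC)c3c(OS(=O)(=O)c4ccc(C)cc4)cc(C)cc13)C[C@H](C)N=C2C | intermediate
20 | (3S)-7-(5-hydroxy-4-methoxy-7-methylnaphthalen-1-yl)-8-methoxy-1,3-dimethyl-3,4-dihydroisoquinolin-6-ol | COc1c2c(cc(O)c1-c1ccc(OC)c3c(O)cc(C)cc13)C[C@H](C)N=C2C | target

Total step count: 13 (each one-pot sequence counted once).
Longest linear sequence: 10 steps (steps 1 to 4 and 8 to 13, from 1 to 20).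

Steps most likely to fail

Step 10. Directed palladation of the crowded, electron-rich acid may be slow, so that opening of the epoxide by the fluorinated alcohol or undirected metalation of the naphthalene ring takes over. The fallback sets out from 13 and comes back at 16. Ruthenium-catalysed carboxylate-directed C–H/O–H annulation of 13 with the acetone-derived sulfoxonium ylide CC(=O)C=S(C)(C)=O ([RuCl2(p-cymene)]2, NaOAc, CF3CH2OH, 100 °C) should give the 3-methylisocoumarin F1. MeLi (1 equiv, THF, −78 °C, AcOH quench) should open the enol lactone to the 1,5-diketone F2. An (R)-selective alcohol dehydrogenase (for example that of Lactobacillus brevis, NADP+, propan-2-ol, buffer/DMSO) should then reduce only the unhindered propan-2-one carbonyl and return hydroxy ketone 16.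

Step 12. After activation of the homobenzylic alcohol, elimination to the conjugated propenylarene or capture of the alkoxyphosphonium ion by the neighbouring ketone oxygen may outrun substitution by azide, and the hindered ketone may be slow in the aza-Wittig closure. The fallback sets out from 16 and comes back at 19; it introduces nitrogen and the stereocenter by reductive amination and not by substitution. Oxidation of 16 with Dess–Martin periodinane should give the 1,5-diketone F2 described above. An (S)-selective amine transaminase (pyridoxal phosphate, isopropylamine as donor, buffer/DMSO, 35 °C) should aminate only the methyl ketone of the side chain, the aryl ketone being shielded by its two ortho substituents, to the (S)-amino ketone F3 (not isolated), which should condense spontaneously to cyclic imine 19.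

Step 8. Protodeboronation of the peri-hindered boronate and slow transmetalation onto the doubly ortho-substituted arylpalladium iodide may erode the coupling, and long reaction times invite insertion of palladium into a sulfonate C–O bond. The fallback sets out from 8 (and from 6 by way of 11) and comes back at 12; it moves the coupling to the unprotected iodoresorcinol ester, whose ortho groups are only hydroxyls. Boronate 11 and 8 (Pd(OAc)2, SPhos, K3PO4, 1,4-dioxane/H2O, 80 °C) should give the biaryl diol ester F4. TsCl/K2CO3 in acetone should sulfonylate O4 selectively, as in step 6, to the monosulfonate F5, and MeI/Cs2CO3 in DMF should then give 12.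

Further compounds
F1 | step 10 | 8-methoxy-3-methyl-7-[4-methoxy-7-methyl-5-(tosyloxy)naphthalen-1-yl]-1-oxo-1H-isochromen-6-yl 4-methylbenzenesulfonate | CC1=Cc2cc(OS(=O)(=O)c3ccc(C)cc3)c(c(OC)c2C(=O)O1)-c1ccc(OC)c2c(OS(=O)(=O)c3ccc(C)cc3)cc(C)cc12
F2 | step 10 | 1-{2-acetyl-3-methoxy-4-[4-methoxy-7-methyl-5-(tosyloxy)naphthalen-1-yl]-5-(tosyloxy)phenyl}propan-2-one | CC(=O)Cc1cc(OS(=O)(=O)c2ccc(C)cc2)c(c(OC)c1C(C)=O)-c1ccc(OC)c2c(OS(=O)(=O)c3ccc(C)cc3)cc(C)cc12
F3 | step 12 | 1-{2-[(2S)-2-aminopropyl]-6-methoxy-5-[4-methoxy-7-methyl-5-(tosyloxy)naphthalen-1-yl]-4-(tosyloxy)phenyl}ethan-1-one | CC(=O)c1c(C[C@H](C)N)cc(OS(=O)(=O)c2ccc(C)cc2)c(c1OC)-c1ccc(OC)c2c(OS(=O)(=O)c3ccc(C)cc3)cc(C)cc12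
F4 | step 8 | methyl 2,4-dihydroxy-3-[4-methoxy-7-methyl-5-(tosyloxy)naphthalen-1-yl]benzoate | COC(=O)c1ccc(O)c(c1O)-c1ccc(OC)c2c(OS(=O)(=O)c3ccc(C)cc3)cc(C)cc12
F5 | step 8 | methyl 2-hydroxy-3-[4-methoxy-7-methyl-5-(tosyloxy)naphthalen-1-yl]-4-(tosyloxy)benzoate | COC(=O)c1ccc(OS(=O)(=O)c2ccc(C)cc2)c(c1O)-c1ccc(OC)c2c(OS(=O)(=O)c3ccc(C)cc3)cc(C)cc12
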